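The late ratio of other capture product to target, the selectivity between the two captures, reads 0.116 in the elm run and 0.128 in the oak run, taking readings from 1.33 h on, although oak holds 3.91 times the substrate of elm.

all flasks: second nucleophile 1.36 M

| run | substrate | first nucleophile | remark | time |
|---|---|---|---|---|
| elm | 0.46 M | 0.91 M | run made earlier |  |
| oak | 1.8 M | 0.91 M | run made earlier |  |
| flask | 0.91 M | 0.910 M |  | 8.0 h |

| run | time / h | other capture product / % | target / % |
|---|---|---|---|
| elm | 0.417 | 3.0 | 19.7 |
| elm | 0.667 | 4.7 | 20.7 |
| elm | 0.833 | 1.7 | 23.5 |
| elm | 1.33 | 2.5 | 24.5 |
| elm | 2.00 | 3.0 | 24.3 |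
| elm | 3.00 | 2.3 | 22.4 |
| elm | 5.00 | 3.4 | 25.5 |
| oak | 0.250 | 3.0 | 14.9 |
| oak | 0.667 | 2.0 | 19.6 |
| oak | 1.33 | 2.8 | 19.1 |
| oak | 2.00 | 2.8 | 19.8 |
| oak | 3.00 | 2.9 | 21.0 |
| oak | 4.00 | 2.7 | 21.9 |
| oak | 5.00 | 2.0 | 21.1 |

(readings scatter by 1 percentage point)

- ratio of other capture product to target at 80 s
- ratio of other capture product to target at 25 min
- ratio of other capture product to target at 8.0 h
- which of other capture product and target there is more of at 8.0 h



I follow one molecule of substrate to the fork where it ends in target or in other capture product. The late ratios of elm and oak stand close together, with a scatter of 1 percentage point on each reading behind them. These are separate runs, so I trust their geometric mean, 0.122. If both nucleophiles compete for the same molecule, that ratio falls as first nucleophile rises. This is my assumption, untested so far, since both runs charged 0.91 M. The late ratio times the charge of first nucleophile comes to 0.111 M; I call this the split number and carry it.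

The second way to the ratio is the earliest readings, and here the ways part: oak gives 0.201 at 0.250 h, elm 0.152 at 0.417 h. In oak, other capture product reads 3.0% at 0.250 h and 2.0% at 5.00 h, while target climbs from 14.9% to 21.1%. A late ratio is a ratio of totals, so it cheats at early times. For the flask I commit to about 0.201 or above at 80 s, a reading with wide scatter, and to 0.122 at 8.0 h, with target ahead.

The forecast gives 0.14 at 80 s, 0.14 at 25 min and 0.125 at 8.0 h, with target ahead. It differs from me at the early time: “The earliest readings (0.15, 0.20) hint that other capture product forms faster than target, but that is within noise.”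

The flask gives 0.264 at 80 s, 0.113 at 25 min and 0.101 at 8.0 h, with target ahead, 22.8% against 2.30%.

    second nucleophile + intermediate → other capture product (k = 0.489 /M/min)
    first nucleophile + intermediate → target (k = 2.17 /M/min)
    substrate → intermediate (k = 0.0741 /min)
    first nucleophile → decomposition product (k = 4.11 × 10⁻⁴ /min)
    2 second nucleophile → self-condensation product (k = 0.156 /M/min)
    intermediate → solvolysis product (k = 5.67 /min)

Part of what holds the flask's ratio down is the self-condensation of second nucleophile: without that step the flask reads 0.340 instead of 0.264 at 80 s and 0.371 instead of 0.101 at 8.0 h. Taken as read, the split number over the flask's charge gives 0.122, which is 1.21 times the flask's ratio. Over the 0.23 M of first nucleophile in a neighbour flask it gives 0.483, which is 1.18 times what that neighbour holds at 8.0 h, 0.408.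

The earlier runs and the new flask were generated by integration on assumed constants, and the scatter is random.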